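**Retrosynthetic overview**

1. Atoms carry the numbers of the target SMILES order (C1 = first methyl). The target is cut at C17–C18 (decarboxylative allylation) and C32–C33 (methyl addition) into a hydroazulene allylic alcohol (C1–C17) and a benzoxepine β-keto acid equivalent (C18–C32, held as a ring-fused dioxinone).
2. The strategy rests on this feature: in the seven-membered ring C2–C3–C4–C5–C6–C12–C15, the methyl-bearing stereocentre C2 sits between C3 and sp2 C15, on the side of C15 away from quaternary C12. C2 (with C1) is therefore inserted last into a six-membered C15 ketone by diazoethane ring expansion; C15=C16 then comes from vinyl addition and 1,3-transposition.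
3. The cis-hydrindanone is built on cyclopentenone (five-membered ring C5–C9): asymmetric Mukaiyama–Michael addition (C6–C12), acrylate Michael addition (C5–C4), Dieckmann closure (C3–C15); C10/O11 by methylenation, epoxidation and hydride opening.
4. The right half comes from geranyl bromide and a dioxinone: γ-alkylation, double Shi epoxidation, then one epoxide cascade that forms the oxepane and the cyclohexane.
5. Ring order: left half five-membered (bought) → six-membered (Dieckmann) → seven-membered (ring expansion); right half oxepane and cyclohexane together; then the halves are joined.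

Key step: step 11

Assumption: the (R)-configured catalyst of step 1 is taken to be the antipode that gives (R) at C6; if the sense of induction is the opposite, the mirror-image catalyst is used. For step 11, the ligand antipode that gives (R) at C2 is assigned by a test reaction.

**Route**

Step 1
Reactants: 1 cyclopent-2-en-1-one; 2 1-methoxy-2-methyl-1-(trimethylsilyloxy)prop-1-ene (silyl ketene acetal of methyl isobutyrate)
Product: 3 methyl 2-methyl-2-[(1R)-3-(trimethylsilyloxy)cyclopent-2-en-1-yl]propanoate
Conditions: B-(o-tolyl)oxazaborolidine from (R)-α,α-diphenylprolinol (20 mol %) activated with Tf2NH (20 mol %), Ph3PO (25 mol %), toluene, −20 °C; non-aqueous work-up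
Reagents that add atoms: none
Why: catalytic asymmetric Mukaiyama–Michael addition in which the chiral boron Lewis acid binds the enone and exposes one face of C6 (set as R), while silyl transfer leaves the enolate as the C9=C5 silyl enol ether, regiodefined for the next C–C bond.

Step 2
Reactants: 3 methyl 2-methyl-2-[(1R)-3-(trimethylsilyloxy)cyclopent-2-en-1-yl]propanoate; 4 methyl acrylate
Product: 5 methyl 3-[(1S,2R)-2-(1-methoxy-2-methyl-1-oxopropan-2-yl)-5-oxocyclopentyl]propanoate
Conditions: TiCl4, CH2Cl2, −78 °C; aq. NaHCO3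
Reagents that add atoms: none
Why: Mukaiyama–Michael addition of the regiodefined silyl enol ether to the TiCl4-activated acrylate should form C5–C4 only at the α-carbon next to C6; the trans arrangement expected at C5 does not matter because this centre stays epimerisable.

Step 3
Reactants: 5 methyl 3-[(1S,2R)-2-(1-methoxy-2-methyl-1-oxopropan-2-yl)-5-oxocyclopentyl]propanoate
Product: 6 methyl (3aR,7aR)-4,4-dimethyl-1,5-dioxooctahydro-1H-indene-6-carboxylate (cis-fused; C6 epimers and enol)
Conditions: KOt-Bu (2.5 equiv), THF, 0 °C → rt; aq. HCl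
Reagents that add atoms: none
Why: Dieckmann condensation in which the propanoate enolate carbon C3 acylates the neopentyl ester carbon C15 and closes the six-membered ring, driven by the stable β-keto ester enolate (bridged Claisen products from the ketone enolate have no enolisable position between their carbonyls and revert); C5, α to the C9 ketone, equilibrates to the cis fusion preferred for a 1-hydrindanone, and any trans epimer is separated and re-equilibrated.

Step 4
Reactants: 6 methyl (3aR,7aR)-4,4-dimethyl-1,5-dioxooctahydro-1H-indene-6-carboxylate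
Product: 7 methyl (3aR,7aR)-4,4-dimethyl-1-methylidene-5-oxooctahydro-1H-indene-6-carboxylate
Conditions: Zn, CH2Br2, TiCl4, THF/CH2Cl2, 0 °C → rt
Reagents that add atoms: dibromomethane, BrCBr
Why: Takai–Lombardo methylenation under non-basic conditions should convert only the free C9 ketone, because the C15 carbonyl is masked as the metal enolate of the β-keto ester, and it leaves C5 unepimerised.

Step 5
Reactants: 7 methyl (3aR,7aR)-4,4-dimethyl-1-methylidene-5-oxooctahydro-1H-indene-6-carboxylate
Product: 8 (3aR,7aR)-4,4-dimethyl-1-methylideneoctahydro-5H-inden-5-one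
Conditions: LiCl, H2O, DMSO, 150 °C
Reagents that add atoms: none
Why: Krapcho dealkoxycarbonylation (chloride attack on the ester methyl, loss of CO2) proceeds under neutral conditions that should not move the exocyclic double bond.

Step 6
Reactants: 8 (3aR,7aR)-4,4-dimethyl-1-methylideneoctahydro-5H-inden-5-one
Product: 9 (3aR,7aR)-4,4-dimethylhexahydrospiro[indene-1,2'-oxiran]-5(4H)-one, spiro carbon R, epoxide oxygen on the face of the ring-fusion hydrogens
Conditions: mCPBA, NaHCO3, CH2Cl2, 0 °C
Reagents that add atoms: mCPBA (3-chloroperoxybenzoic acid), OOC(=O)c1cccc(Cl)c1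
Why: Prilezhaev epoxidation of the 1,1-disubstituted alkene is much faster than Baeyer–Villiger oxidation of the α-quaternary ketone, and the peracid approaches the convex face of the cis-hydrindane (the face of H5 and H6), which places O11 there and fixes C9.

Step 7
Reactants: 9 (3aR,7aR)-4,4-dimethylhexahydrospiro[indene-1,2'-oxiran]-5(4H)-one
Product: 10 (1R,3aR,7aR)-1,4,4-trimethyloctahydro-1H-indene-1,5-diol (both epimers at the secondary carbinol)
Conditions: LiAlH4, THF, 0 °C → rt
Reagents that add atoms: none
Why: SN2 hydride opening of the spiro-epoxide at its CH2 carbon gives the C10 methyl and the tertiary C9 alcohol without touching the C9 configuration; the C15 ketone is reduced as well and is restored in step 8.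

Step 8
Reactants: 10 (1R,3aR,7aR)-1,4,4-trimethyloctahydro-1H-indene-1,5-diol
Product: 11 (1R,3aR,7aR)-1-hydroxy-1,4,4-trimethyloctahydro-5H-inden-5-one
Conditions: Dess–Martin periodinane, NaHCO3, CH2Cl2, rt
Reagents that add atoms: none
Why: Dess–Martin oxidation returns the C15 ketone from either carbinol epimer, while the tertiary C9 alcohol cannot be oxidised.

Step 9
Reactants: 11 (1R,3aR,7aR)-1-hydroxy-1,4,4-trimethyloctahydro-5H-inden-5-one
Product: 12 (1R,3aR,7aR)-1-[(tert-butyldimethylsilyl)oxy]-1,4,4-trimethyloctahydro-5H-inden-5-one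
Conditions: TBSOTf, 2,6-lutidine, CH2Cl2, 0 °C
Reagents that add atoms: tert-butyldimethylsilyl triflate, CC(C)(C)[Si](C)(C)OS(=O)(=O)C(F)(F)F
Why: silylation of the tertiary alcohol with the silyl triflate and a hindered base (silyl ether protection) covers O11 for the Lewis-acid and organometallic steps that follow; no stereocentre is affected.

Step 10
Reactants: 13 N-ethyl-N-nitrosourea
Product: 14 diazoethane (cold toluene solution, dried over KOH pellets, titrated)
Conditions: 40% aq. KOH, toluene, 0 °C
Reagents that add atoms: none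
Why: base-induced cleavage of the N-nitrosourea is the standard way to generate a non-stabilised diazoalkane, which is used at once in solution.

Step 11
Reactants: 12 (1R,3aR,7aR)-1-[(tert-butyldimethylsilyl)oxy]-1,4,4-trimethyloctahydro-5H-inden-5-one; 14 diazoethane
Product: 16 (1R,3aR,6R,8aR)-1-[(tert-butyldimethylsilyl)oxy]-1,4,4,6-tetramethyloctahydroazulen-5(1H)-one, via diazonium betaine 15 (not isolated)
Conditions: Sc(OTf)3 (10 mol %), C3-symmetric 1,1,1-tris(4-isopropyl-4,5-dihydrooxazol-2-yl)ethane (11 mol %, enantiomer as required for 16), toluene, −78 → −40 °C, slow addition of 14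
Reagents that add atoms: none
Why: The scandium–tris(oxazoline) Lewis acid binds the C15 carbonyl, the nucleophilic carbon of diazoethane adds to give betaine 15, and the C15–C3 bond, antiperiplanar to the departing N2, shifts to the diazo carbon, so that C2 with its methyl C1 is inserted between C15 and C3 and the bonds C2–C15 and C2–C3 are formed. The closest known reaction type is the Lewis-acid-catalysed homologation of cyclic ketones with non-stabilised diazoalkanes (a Tiffeneau–Demjanov-type ring enlargement), including its scandium-catalysed asymmetric form. No ring is closed end to end: the seven-membered ring C2–C3–C4–C5–C6–C12–C15 arises by enlargement of the six-membered ring through the 1,2-shift. The new stereocentre C2 (R) is set by the chiral ligand, which decides which face of the diazo carbon bonds to the bound carbonyl and hence where the methyl group lies in the migrating betaine; the ketone is isolated without base so that this α-centre is not epimerised. The step needs migration of C3 and not C12, and a single insertion: the quaternary C12 is the more hindered group and should not take the antiperiplanar position, and the product ketone, flanked by quaternary C12 and tertiary C2, should be too hindered to react again.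

Step 12
Reactants: 16 (1R,3aR,6R,8aR)-1-[(tert-butyldimethylsilyl)oxy]-1,4,4,6-tetramethyloctahydroazulen-5(1H)-one
Product: 17 (1R,3aR,6R,8aR)-1-[(tert-butyldimethylsilyl)oxy]-5-ethenyl-1,4,4,6-tetramethyldecahydroazulen-5-ol (configuration at the new carbinol carbon open, of no consequence)
Conditions: CH2=CHMgBr, CeCl3, THF, −78 → 0 °C
Reagents that add atoms: vinylmagnesium bromide, C=C[Mg]Br
Why: cerium-promoted Grignard 1,2-addition to the hindered, enolisable C15 ketone brings in C16 and C17 without enolisation, so C2 is not epimerised; the new C15 carbinol centre disappears in step 13.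

Step 13
Reactants: 17 (1R,3aR,6R,8aR)-1-[(tert-butyldimethylsilyl)oxy]-5-ethenyl-1,4,4,6-tetramethyldecahydroazulen-5-ol
Product: 18 (2E)-2-[(1R,3aR,6R,8aR)-1-[(tert-butyldimethylsilyl)oxy]-1,4,4,6-tetramethyloctahydroazulen-5(1H)-ylidene]ethan-1-ol
Conditions: Ph3SiOReO3 (3 mol %), Et2O, −50 → 0 °C
Reagents that add atoms: none
Why: rhenium-oxo-catalysed 1,3-transposition of the allylic alcohol ([3,3] shift of the perrhenate ester) is driven to the primary alcohol by relief of strain at C15, and its reversibility should give the E isomer, with C17 on the side of C2 and away from quaternary C12.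

Step 14
Reactants: 19 2,2,6-trimethyl-4H-1,3-dioxin-4-one; 20 geranyl bromide
Product: 22 2,2-dimethyl-6-[(3E)-4,8-dimethylnona-3,7-dien-1-yl]-4H-1,3-dioxin-4-one, via lithium dienolate 21 (not isolated)
Conditions: LiN(i-Pr)2, DMPU, THF, −78 °C; then 20, −78 → −20 °C
Reagents that add atoms: none
Why: vinylogous enolate alkylation, in which γ-deprotonation gives the dienolate and the allylic bromide reacts at the γ-carbon (C31) by SN2; no stereocentre is formed and the E double bond of the geranyl unit is untouched.

Step 15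
Reactants: 22 2,2-dimethyl-6-[(3E)-4,8-dimethylnona-3,7-dien-1-yl]-4H-1,3-dioxin-4-one
Product: 23 6-{2-[(2R,3R)-3-{2-[(2R)-3,3-dimethyloxiran-2-yl]ethyl}-3-methyloxiran-2-yl]ethyl}-2,2-dimethyl-4H-1,3-dioxin-4-one
Conditions: D-fructose-derived Shi ketone (0.5 equiv), KHSO5 (as Oxone), K2CO3, Bu4NHSO4, Na2B4O7 buffer, MeCN/CH2(OMe)2/H2O, 0 °C
Reagents that add atoms: potassium peroxymonosulfate, [K+].[O-]S(=O)(=O)OO
Why: Shi asymmetric epoxidation, in which the chiral dioxirane epoxidises both electron-rich trisubstituted alkenes through the spiro transition state and sets C19, C29 and C23 (all R), while the electron-poor dioxinone double bond should be left alone.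

Step 16
Reactants: 23 6-{2-[(2R,3R)-3-{2-[(2R)-3,3-dimethyloxiran-2-yl]ethyl}-3-methyloxiran-2-yl]ethyl}-2,2-dimethyl-4H-1,3-dioxin-4-one
Product: 24 tricyclic dioxinone: 2,2-dimethyl-1,3-dioxin-4-one fused through C18=C32 to the cyclohexene ring of the trans-fused (3R,5aR,9aR)-3-[(tert-butyldimethylsilyl)oxy]-2,2,5a-trimethyl-octahydro-1-benzoxepine
Conditions: TBSOTf (1.2 equiv), 2,6-di-tert-butyl-4-methylpyridine, CH2Cl2, −78 °C
Reagents that add atoms: tert-butyldimethylsilyl triflate, CC(C)(C)[Si](C)(C)OS(=O)(=O)C(F)(F)F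
Why: Proposed new method: silylation of the terminal epoxide makes its tertiary carbon C25 electrophilic, the oxygen of the neighbouring epoxide (O28) attacks it, and the resulting epoxonium ion is opened with inversion at its tertiary carbon C19 by C18 of the dioxinone, an enol-ether carbon, after which loss of the C18 proton restores the dioxinone; the closest known reaction types are silyl-triflate-promoted oxa-/carbacyclisation cascades of polyepoxides that end in enol silanes or alkenes and the capture of oxocarbenium ions by the α-carbon of dioxinones in Prins cyclisations; the trans ring fusion and the configurations at C19, C29 and C23 follow from the E epoxide geometry, anti opening at C19 and retention at the two carbons that keep their C–O bonds.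

Step 17
Reactants: 24 tricyclic dioxinone; 18 (2E)-2-[(1R,3aR,6R,8aR)-1-[(tert-butyldimethylsilyl)oxy]-1,4,4,6-tetramethyloctahydroazulen-5(1H)-ylidene]ethan-1-ol
Product: 26 (2E)-2-[(1R,3aR,6R,8aR)-1-[(tert-butyldimethylsilyl)oxy]-1,4,4,6-tetramethyloctahydroazulen-5(1H)-ylidene]ethyl (3R,5aR,9aR)-3-[(tert-butyldimethylsilyl)oxy]-2,2,5a-trimethyl-7-oxodecahydro-1-benzoxepine-6-carboxylate (C18 epimers and enol), via acylketene 25 (not isolated)
Conditions: toluene, 120 °C (sealed tube)
Reagents that add atoms: none
Why: thermal retro-[4+2] fragmentation of the dioxinone releases acetone and the α-oxoketene, which the primary allylic alcohol traps (acylketene esterification) under neutral conditions that leave both silyl ethers and the trisubstituted alkene alone.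

Step 18
Reactants: 26 allyl β-keto ester
Product: 27 (3R,5aR,6R,9aR)-3-[(tert-butyldimethylsilyl)oxy]-6-{(2E)-2-[(1R,3aR,6R,8aR)-1-[(tert-butyldimethylsilyl)oxy]-1,4,4,6-tetramethyloctahydroazulen-5(1H)-ylidene]ethyl}-2,2,5a-trimethyloctahydro-1-benzoxepin-7(2H)-one
Conditions: Pd(PPh3)4 (5 mol %), THF, rt
Reagents that add atoms: none
Why: Tsuji decarboxylative allylation, in which zerovalent palladium ionises the allylic ester to a π-allyl complex and the β-keto carboxylate, C18 bonds to the less hindered allyl terminus C17 (C15 is fully substituted), CO2 is lost, and ketonisation by axial protonation on the face away from the axial C19 methyl should leave the new chain equatorial (18R), the arrangement also expected to be favoured at equilibrium; the E geometry of C15=C16 is the less strained one and should be kept.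

Step 19
Reactants: 27 allylated ketone
Product: 28 (3R,5aR,6R,7S,9aR)-3-[(tert-butyldimethylsilyl)oxy]-6-{(2E)-2-[(1R,3aR,6R,8aR)-1-[(tert-butyldimethylsilyl)oxy]-1,4,4,6-tetramethyloctahydroazulen-5(1H)-ylidene]ethyl}-2,2,5a,7-tetramethyldecahydro-1-benzoxepin-7-ol
Conditions: MeMgBr, CeCl3, THF, −78 °C
Reagents that add atoms: methylmagnesium bromide, C[Mg]Br
Why: cerium-promoted Grignard addition to the C32 ketone, in which the axial C19 methyl blocks axial attack so that the methyl group C33 enters equatorially and the C32 hydroxyl ends up axial, cis to the C19 methyl (7S), without enolisation at C18.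

Step 20
Reactants: 28 bis-silyl ether
Product: 29 (3R,5aR,6R,7S,9aR)-6-{(2E)-2-[(1R,3aR,6R,8aR)-1-hydroxy-1,4,4,6-tetramethyloctahydroazulen-5(1H)-ylidene]ethyl}-2,2,5a,7-tetramethyldecahydro-1-benzoxepine-3,7-diol (CNP0167890.2)
Conditions: TBAF, THF, 60 °C
Reagents that add atoms: none
Why: fluoride-mediated desilylation removes the secondary and, on warming, the tertiary silyl ether; no stereocentre or double bond is touched.

**Compound list**

1 | cyclopent-2-en-1-one | O=C1C=CCC1 | starting material
2 | 1-methoxy-2-methyl-1-(trimethylsilyloxy)prop-1-ene | COC(O[Si](C)(C)C)=C(C)C | starting material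
3 | methyl 2-methyl-2-[(1R)-3-(trimethylsilyloxy)cyclopent-2-en-1-yl]propanoate | COC(=O)C(C)(C)[C@@H]1CCC(O[Si](C)(C)C)=C1 | intermediate
4 | methyl acrylate | C=CC(=O)OC | starting material
5 | methyl 3-[(1S,2R)-2-(1-methoxy-2-methyl-1-oxopropan-2-yl)-5-oxocyclopentyl]propanoate | COC(=O)CC[C@@H]1C(=O)CC[C@H]1C(C)(C)C(=O)OC | intermediate
6 | methyl (3aR,7aR)-4,4-dimethyl-1,5-dioxooctahydro-1H-indene-6-carboxylate | COC(=O)C1C[C@@H]2[C@@H](CCC2=O)C(C)(C)C1=O | intermediate
7 | methyl (3aR,7aR)-4,4-dimethyl-1-methylidene-5-oxooctahydro-1H-indene-6-carboxylate | COC(=O)C1C[C@@H]2[C@@H](CCC2=C)C(C)(C)C1=O | intermediate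
8 | (3aR,7aR)-4,4-dimethyl-1-methylideneoctahydro-5H-inden-5-one | O=C1CC[C@@H]2[C@@H](CCC2=C)C1(C)C | intermediate
9 | (3aR,7aR)-4,4-dimethylhexahydrospiro[indene-1,2'-oxiran]-5(4H)-one, spiro carbon R | O=C1CC[C@@H]2[C@@H](CC[C@]23CO3)C1(C)C | intermediate
10 | (1R,3aR,7aR)-1,4,4-trimethyloctahydro-1H-indene-1,5-diol | OC1CC[C@@H]2[C@@H](CC[C@@]2(C)O)C1(C)C | intermediate
11 | (1R,3aR,7aR)-1-hydroxy-1,4,4-trimethyloctahydro-5H-inden-5-one | O=C1CC[C@@H]2[C@@H](CC[C@@]2(C)O)C1(C)C | intermediate
12 | (1R,3aR,7aR)-1-[(tert-butyldimethylsilyl)oxy]-1,4,4-trimethyloctahydro-5H-inden-5-one | O=C1CC[C@@H]2[C@@H](CC[C@@]2(C)O[Si](C)(C)C(C)(C)C)C1(C)C | intermediate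
13 | N-ethyl-N-nitrosourea | CCN(N=O)C(N)=O | starting material
14 | diazoethane | CC=[N+]=[N-] | intermediate
15 | diazonium betaine from addition of 14 to C15 of 12 | CC([N+]#N)C1([O-])CC[C@@H]2[C@@H](CC[C@@]2(C)O[Si](C)(C)C(C)(C)C)C1(C)C | intermediate
16 | (1R,3aR,6R,8aR)-1-[(tert-butyldimethylsilyl)oxy]-1,4,4,6-tetramethyloctahydroazulen-5(1H)-one | C[C@@H]1CC[C@@H]2[C@@H](CC[C@@]2(C)O[Si](C)(C)C(C)(C)C)C(C)(C)C1=O | intermediate
17 | (1R,3aR,6R,8aR)-1-[(tert-butyldimethylsilyl)oxy]-5-ethenyl-1,4,4,6-tetramethyldecahydroazulen-5-ol | C[C@@H]1CC[C@@H]2[C@@H](CC[C@@]2(C)O[Si](C)(C)C(C)(C)C)C(C)(C)C1(O)C=C | intermediate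
18 | (2E)-2-[(1R,3aR,6R,8aR)-1-[(tert-butyldimethylsilyl)oxy]-1,4,4,6-tetramethyloctahydroazulen-5(1H)-ylidene]ethan-1-ol | C[C@@H]1CC[C@@H]2[C@@H](CC[C@@]2(C)O[Si](C)(C)C(C)(C)C)C(C)(C)/C1=C/CO | intermediate
19 | 2,2,6-trimethyl-4H-1,3-dioxin-4-one | CC1=CC(=O)OC(C)(C)O1 | starting material
20 | geranyl bromide | CC(C)=CCC/C(C)=C/CBr | starting material
21 | lithium 2,2-dimethyl-6-methylidene-6H-1,3-dioxin-4-olate | [Li]OC1=CC(=C)OC(C)(C)O1 | intermediate
22 | 2,2-dimethyl-6-[(3E)-4,8-dimethylnona-3,7-dien-1-yl]-4H-1,3-dioxin-4-one | CC(C)=CCC/C(C)=C/CCC1=CC(=O)OC(C)(C)O1 | intermediate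
23 | 6-{2-[(2R,3R)-3-{2-[(2R)-3,3-dimethyloxiran-2-yl]ethyl}-3-methyloxiran-2-yl]ethyl}-2,2-dimethyl-4H-1,3-dioxin-4-one | O=C1C=C(CC[C@H]2O[C@]2(C)CC[C@H]2OC2(C)C)OC(C)(C)O1 | intermediate
24 | tricyclic dioxinone, (3R,5aR,9aR)-3-[(tert-butyldimethylsilyl)oxy]-2,2,5a-trimethyl benzoxepine fused at C18=C32 to 2,2-dimethyl-1,3-dioxin-4-one | O=C1OC(C)(C)OC2=C1[C@@]3(C)CC[C@@H](O[Si](C)(C)C(C)(C)C)C(C)(C)O[C@@H]3CC2 | intermediate
25 | acylketene, (3R,5aR,9aR)-3-[(tert-butyldimethylsilyl)oxy]-2,2,5a-trimethyl-6-(oxomethylidene)octahydro-1-benzoxepin-7(2H)-one | O=C=C1C(=O)CC[C@H]2OC(C)(C)[C@H](O[Si](C)(C)C(C)(C)C)CC[C@]12C | intermediate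
26 | (2E)-2-[(1R,3aR,6R,8aR)-1-[(tert-butyldimethylsilyl)oxy]-1,4,4,6-tetramethyloctahydroazulen-5(1H)-ylidene]ethyl (3R,5aR,9aR)-3-[(tert-butyldimethylsilyl)oxy]-2,2,5a-trimethyl-7-oxodecahydro-1-benzoxepine-6-carboxylate | C[C@@H]1CC[C@@H]2[C@@H](CC[C@@]2(C)O[Si](C)(C)C(C)(C)C)C(C)(C)/C1=C/COC(=O)C1C(=O)CC[C@H]2OC(C)(C)[C@H](O[Si](C)(C)C(C)(C)C)CC[C@]12C | intermediate
27 | (3R,5aR,6R,9aR)-3-[(tert-butyldimethylsilyl)oxy]-6-{(2E)-2-[(1R,3aR,6R,8aR)-1-[(tert-butyldimethylsilyl)oxy]-1,4,4,6-tetramethyloctahydroazulen-5(1H)-ylidene]ethyl}-2,2,5a-trimethyloctahydro-1-benzoxepin-7(2H)-one | C[C@@H]1CC[C@@H]2[C@@H](CC[C@@]2(C)O[Si](C)(C)C(C)(C)C)C(C)(C)/C1=C/C[C@@H]1[C@@]2(C)CC[C@@H](O[Si](C)(C)C(C)(C)C)C(C)(C)O[C@@H]2CCC1=O | intermediate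
28 | (3R,5aR,6R,7S,9aR)-3-[(tert-butyldimethylsilyl)oxy]-6-{(2E)-2-[(1R,3aR,6R,8aR)-1-[(tert-butyldimethylsilyl)oxy]-1,4,4,6-tetramethyloctahydroazulen-5(1H)-ylidene]ethyl}-2,2,5a,7-tetramethyldecahydro-1-benzoxepin-7-ol | C[C@@H]1CC[C@@H]2[C@@H](CC[C@@]2(C)O[Si](C)(C)C(C)(C)C)C(C)(C)/C1=C/C[C@@H]1[C@@]2(C)CC[C@@H](O[Si](C)(C)C(C)(C)C)C(C)(C)O[C@@H]2CC[C@]1(C)O | intermediate
29 | (3R,5aR,6R,7S,9aR)-6-{(2E)-2-[(1R,3aR,6R,8aR)-1-hydroxy-1,4,4,6-tetramethyloctahydroazulen-5(1H)-ylidene]ethyl}-2,2,5a,7-tetramethyldecahydro-1-benzoxepine-3,7-diol | C[C@@H]1CC[C@@H]2[C@@H](CC[C@@]2(C)O)C(C)(C)/C1=C/C[C@@H]1[C@@]2(C)CC[C@@H](O)C(C)(C)O[C@@H]2CC[C@]1(C)O | target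

**Step count and risks**

Total step count: 20. Longest linear sequence: 16 (steps 1–9, 11–13, 17–20).

Steps most likely to fail:

1. Step 16 (proposed new method). The cascade may stop before the C–C bond is made, by proton loss from the oxonium stage, capture by triflate or a hydride shift to a ketone, because the dioxinone is a weaker π-nucleophile than an enol silane. The fallback sets out from 23 and uses the established enol-silane terminator. Heating 23 with methanol in toluene (110 °C) opens the dioxinone to methyl β-keto ester F1. O-Silylation (NaH, TBSCl, THF, 0 °C) gives silyl enol ether F2. TBSOTf with 2,6-di-tert-butyl-4-methylpyridine (CH2Cl2, −78 °C) then runs the oxa-/carbacyclisation to bicyclic β-keto ester F3. Transesterification of F3 with alcohol 18 (DMAP cat., toluene, reflux, 4 Å sieves) gives 26, where the route is rejoined.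

2. Step 11 (key step). Addition to the hindered carbonyl may be slow against decomposition of diazoethane, epoxide formation may compete, or C2 may form with the wrong configuration if substrate and ligand preferences oppose each other. The fallback sets out from 12 and introduces the methyl group separately. Homologation with trimethylsilyldiazomethane (Sc(OTf)3 cat., CH2Cl2, −78 °C; desilylating acidic work-up) gives cycloheptanone F4, which can enolise only towards C2. Its lithium enolate (LiN(i-Pr)2, THF, −78 °C) is methylated with MeI, expected on the convex face (the face of H5 and H6), to give 16.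

3. Step 18. The hindered π-allyl complex may lose a β-hydrogen (diene formation alongside simple protonation of the ketone), or the C–C bond may form with the wrong C18 configuration. The fallback sets out from 17 and 24 and uses a thermal Carroll rearrangement. Heating the tertiary vinyl carbinol 17 with 24 (xylene, 140 °C) lets acylketene 25 acylate the tertiary alcohol to allylic β-keto ester F5. Its enol undergoes the [3,3] shift that forms C17–C18 and the C15=C16 double bond. The resulting β-keto acid F6 loses CO2 under the same conditions and gives 27, where the route is rejoined without palladium and without steps 13 and 17.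

Further compounds
F1 | step 16 | methyl 5-[(2R,3R)-3-{2-[(2R)-3,3-dimethyloxiran-2-yl]ethyl}-3-methyloxiran-2-yl]-3-oxopentanoate | COC(=O)CC(=O)CC[C@H]1O[C@]1(C)CC[C@H]1OC1(C)C
F2 | step 16 | methyl (2Z)-3-[(tert-butyldimethylsilyl)oxy]-5-[(2R,3R)-3-{2-[(2R)-3,3-dimethyloxiran-2-yl]ethyl}-3-methyloxiran-2-yl]pent-2-enoate | COC(=O)/C=C(\O[Si](C)(C)C(C)(C)C)CC[C@H]1O[C@]1(C)CC[C@H]1OC1(C)C
F3 | step 16 | methyl (3R,5aR,9aR)-3-[(tert-butyldimethylsilyl)oxy]-2,2,5a-trimethyl-7-oxodecahydro-1-benzoxepine-6-carboxylate | COC(=O)C1C(=O)CC[C@H]2OC(C)(C)[C@H](O[Si](C)(C)C(C)(C)C)CC[C@]12C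
F4 | step 11 | (1R,3aR,8aR)-1-[(tert-butyldimethylsilyl)oxy]-1,4,4-trimethyloctahydroazulen-5(1H)-one | O=C1CCC[C@@H]2[C@@H](CC[C@@]2(C)O[Si](C)(C)C(C)(C)C)C1(C)C
F5 | step 18 | (1R,3aR,6R,8aR)-1-[(tert-butyldimethylsilyl)oxy]-5-ethenyl-1,4,4,6-tetramethyldecahydroazulen-5-yl (3R,5aR,9aR)-3-[(tert-butyldimethylsilyl)oxy]-2,2,5a-trimethyl-7-oxodecahydro-1-benzoxepine-6-carboxylate | C[C@@H]1CC[C@@H]2[C@@H](CC[C@@]2(C)O[Si](C)(C)C(C)(C)C)C(C)(C)C1(C=C)OC(=O)C1C(=O)CC[C@H]2OC(C)(C)[C@H](O[Si](C)(C)C(C)(C)C)CC[C@]12C
F6 | step 18 | (3R,5aR,9aR)-3-[(tert-butyldimethylsilyl)oxy]-6-{(2E)-2-[(1R,3aR,6R,8aR)-1-[(tert-butyldimethylsilyl)oxy]-1,4,4,6-tetramethyloctahydroazulen-5(1H)-ylidene]ethyl}-2,2,5a-trimethyl-7-oxodecahydro-1-benzoxepine-6-carboxylic acid | C[C@@H]1CC[C@@H]2[C@@H](CC[C@@]2(C)O[Si](C)(C)C(C)(C)C)C(C)(C)/C1=C/CC1(C(=O)O)C(=O)CC[C@H]2OC(C)(C)[C@H](O[Si](C)(C)C(C)(C)C)CC[C@]12C
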